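Retrosynthesis: the angelate C3–O bond is cut first, then the C11=C13 methylene and the C12 ester level; C5–C10 and C6–C7 are then cut together (intramolecular [4+2]); the open chain is cut at C7=C8 (olefination) and C5≡C6 (alkyne homologation), which leaves neryl acetate.
Enabling feature: C5=C6 lies at the ring fusion between quaternary C10 and C7, so rings A and B together are the 1,4-cyclohexadiene adduct of a C5≡C6 alkyne and a C10=C9–C8=C7 diene tied through C1–C4; the extra C8=C9 bond is hydrogenated afterwards.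
Forward order: neryl acetate supplies C8–C10, C1–C5, C14 and C15; C6 comes by homologation and C7, C11, C12 by Julia–Kocienski olefination; rings A and B close together in one step; C13, the methyl ester and the angelate follow.
Strengthening: an unactivated alkyne would need temperatures at which the Z-diene undergoes 1,5-hydrogen shift, so the alkyne is activated as its phenylsulfonyl derivative, a traceless group removed later with Na(Hg).
Stereochemistry: C4 from Sharpless epoxidation (D-(−)-tartrate); C3 by invertive epoxide opening; the cis C7/C10 relation from the Z-C9=C10 (nerol) and E-C7=C8 (olefination) geometry; their absolute sense from the C3/C4-controlled chair tether in the cycloaddition.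
Purchased: neryl acetate (the acetate of nerol), (3-bromopropoxy)(tert-butyl)dimethylsilane and angelic acid.

Key step: step 13

Remark: locants C1–C15 are the eudesmane locants of the target throughout (C3 acyloxy carbon, C4 carbinol, C5=C6, C7 arm-bearing carbon, C10 quaternary carbon, C11–C13 acrylate, C14 and C15 methyls); the sulfonyl alkyne of step 12 is assumed to be kept cold and used at once.

Step 1
Reactants: 1 neryl acetate, (2Z)-3,7-dimethylocta-2,6-dien-1-yl acetate
Product: 2 (2Z,6E)-8-hydroxy-3,7-dimethylocta-2,6-dien-1-yl acetate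
Conditions: SeO2 (cat.), t-BuOOH, salicylic acid (cat.), CH2Cl2, rt
Reagents that add atoms: selenium dioxide, O=[Se]=O; tert-butyl hydroperoxide, CC(C)(C)OO
Why: Selenium dioxide allylic oxidation (ene reaction, then 2,3-sigmatropic shift) hydroxylates the E-methyl of the electron-richer distal trisubstituted alkene, the C9=C10 alkene being deactivated by its allylic acetate.

Step 2
Reactants: 2 E-allylic alcohol
Product: 3 (2Z)-5-[(2R,3R)-3-(hydroxymethyl)-3-methyloxiran-2-yl]-3-methylpent-2-en-1-yl acetate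
Conditions: Ti(OiPr)4 (cat.), D-(−)-diisopropyl tartrate (cat.), t-BuOOH, 4 Å molecular sieves, CH2Cl2, −20 °C
Reagents that add atoms: tert-butyl hydroperoxide, CC(C)(C)OO
Why: Sharpless asymmetric epoxidation of the E-2-methyl allylic alcohol, in which the titanium D-(−)-tartrate catalyst should deliver oxygen to the face giving the (2R,3R)-epoxide, so that the C4–O bond has its final R configuration and the C3–O bond is placed for later inversion.

Step 3
Reactants: 3 epoxy alcohol
Product: 4 (2Z,6S,7R)-1-(acetyloxy)-7,8-dihydroxy-3,7-dimethyloct-2-en-6-yl benzoate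
Conditions: Ti(OiPr)4, PhCO2H, CH2Cl2, rt
Reagents that add atoms: benzoic acid, OC(=O)c1ccccc1
Why: Titanium-mediated regioselective opening of a 2,3-epoxy alcohol, in which benzoate attacks C3 (the carbon remote from the carbinol) of the titanium epoxy-alkoxide chelate by SN2 with inversion (3S) while the fully substituted C4 keeps its oxygen with retention (4R), giving the erythro pattern that becomes the cis-3,4-diol of ring A.

Step 4
Reactants: 4 diol benzoate
Product: 5 (2Z,6S,7S)-1-(acetyloxy)-7-hydroxy-3,7-dimethyl-8-oxooct-2-en-6-yl benzoate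
Conditions: SO3·pyridine, DMSO, Et3N, CH2Cl2, 0 °C
Reagents that add atoms: none
Why: Parikh–Doering oxidation takes the primary alcohol to the aldehyde without touching the tertiary carbinol or risking glycol cleavage, and since C4 carries no hydrogen neither epimerisation nor β-elimination of the benzoate is possible.

Step 5
Reactants: 5 α-hydroxy aldehyde
Product: 7 (2Z,6S,7R)-3,7-dimethylnon-2-en-8-yne-1,6,7-triol, via alkyne diester 6 (not isolated)
Conditions: dimethyl (1-diazo-2-oxopropyl)phosphonate, K2CO3, MeOH, 0 °C → rt, then 40 °C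
Reagents that add atoms: dimethyl (1-diazo-2-oxopropyl)phosphonate, COP(=O)(OC)C(=[N+]=[N-])C(C)=O
Why: Ohira–Bestmann (Seyferth–Gilbert) homologation turns the aldehyde into the terminal alkyne C5≡C6 without affecting the quaternary C4, and the same K2CO3/methanol medium then methanolyses the acetate and the benzoate.

Step 6
Reactants: 7 alkyne triol
Product: 8 (2Z,6S,7R)-6,7-dihydroxy-3,7-dimethylnon-2-en-8-ynal
Conditions: MnO2, CH2Cl2, rt
Reagents that add atoms: none
Why: MnO2 oxidation is selective for the allylic primary alcohol, leaves the saturated secondary and the tertiary propargylic carbinols alone, and under neutral conditions should keep the Z geometry of C9=C10.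

Step 7
Reactants: 8 enal diol
Product: 9 (2Z,6S,7R)-6-[(tert-butyldimethylsilyl)oxy]-7-hydroxy-3,7-dimethylnon-2-en-8-ynal
Conditions: TBSOTf (1.05 equiv), 2,6-lutidine, CH2Cl2, −78 °C
Reagents that add atoms: tert-butyldimethylsilyl trifluoromethanesulfonate, CC(C)(C)[Si](C)(C)OS(=O)(=O)C(F)(F)F
Why: Selective O-silylation, the silyl triflate at −78 °C distinguishing the secondary C3 hydroxyl from the tertiary propargylic C4 hydroxyl on steric grounds.

Step 8
Reactants: 10 (3-bromopropoxy)(tert-butyl)dimethylsilane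
Product: 11 5-({3-[(tert-butyldimethylsilyl)oxy]propyl}sulfanyl)-1-phenyl-1H-tetrazole
Conditions: 1-phenyl-1H-tetrazole-5-thiol, K2CO3, acetone, rt
Reagents that add atoms: 1-phenyl-1H-tetrazole-5-thiol, Sc1nnnn1-c1ccccc1
Why: SN2 S-alkylation of the acidic tetrazolethiol by the primary bromide.

Step 9
Reactants: 11 tetrazolyl sulfide
Product: 12 5-({3-[(tert-butyldimethylsilyl)oxy]propyl}sulfonyl)-1-phenyl-1H-tetrazole
Conditions: (NH4)6Mo7O24·4H2O (cat.), 30% H2O2, EtOH, 0 °C → rt
Reagents that add atoms: hydrogen peroxide, OO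
Why: Molybdate-catalysed peroxide oxidation of the sulfide to the sulfone, the usual entry to Julia–Kocienski reagents, which leaves the primary silyl ether intact.

Step 10
Reactants: 9 silyloxy enal; 12 tetrazolyl sulfone
Product: 13 (3R,4S,7Z,9E)-4,12-bis[(tert-butyldimethylsilyl)oxy]-3,7-dimethyldodeca-7,9-dien-1-yn-3-ol
Conditions: 12, KN(SiMe3)2, DME, −60 °C; then 9, −60 °C → rt
Reagents that add atoms: none
Why: Julia–Kocienski olefination, in which the potassium salt of the phenyltetrazolyl sulfone adds to the enal and Smiles rearrangement with loss of SO2 should give the new C7=C8 bond with E geometry while the Z-C9=C10 bond from nerol is kept, the tertiary hydroxyl and alkyne C–H being too weakly acidic to quench the reagent.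

Step 11
Reactants: 13 terminal dienyne
Product: 14 (3R,4S,7Z,9E)-4,12-bis[(tert-butyldimethylsilyl)oxy]-3,7-dimethyl-1-(phenylsulfanyl)dodeca-7,9-dien-1-yn-3-ol
Conditions: n-BuLi (2.1 equiv), THF, −78 °C; PhSSPh, −78 → 0 °C
Reagents that add atoms: diphenyl disulfide, c1ccccc1SSc1ccccc1
Why: Deprotonation of the hydroxyl and the alkyne C–H followed by electrophilic thiolation of the lithium acetylide with the disulfide gives the alkynyl sulfide.

Step 12
Reactants: 14 alkynyl sulfide
Product: 15 (3R,4S,7Z,9E)-1-(benzenesulfonyl)-4,12-bis[(tert-butyldimethylsilyl)oxy]-3,7-dimethyldodeca-7,9-dien-1-yn-3-ol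
Conditions: (NH4)6Mo7O24·4H2O (cat.), 30% H2O2, EtOH/THF, 0 °C
Reagents that add atoms: hydrogen peroxide, OO
Why: Molybdate-catalysed peroxide oxidation acts at the nucleophilic sulfur far faster than at the conjugated diene and turns the alkynyl sulfide into the strongly electron-poor alkynyl sulfone.

Step 13
Reactants: 15 sulfonyl dienyne
Product: 16 (1R,2S,4aR,7R)-8-(benzenesulfonyl)-2-[(tert-butyldimethylsilyl)oxy]-7-{2-[(tert-butyldimethylsilyl)oxy]ethyl}-1,4a-dimethyl-1,2,3,4,4a,7-hexahydronaphthalen-1-ol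
Conditions: toluene (0.01 M), BHT (cat.), 80 °C
Reagents that add atoms: none
Why: The electron-poor phenylsulfonyl alkyne C5≡C6 adds suprafacially to the s-cis C10=C9–C8=C7 diene in a concerted, asynchronous normal-demand Diels–Alder reaction that forms C5–C10 and C6–C7 and leaves C5=C6 at the ring fusion. The closest known reaction type is the thermal intramolecular Diels–Alder reaction of tethered dienes with acetylenic sulfones (acetylene equivalents) and of Z-dienes that carry the tether on the inside position. Ring B (C5, C6, C7, C8, C9, C10) is the six-membered ring created by the cycloaddition itself, and ring A (C1–C5, C10) closes in the fused mode as the tether ring when C5 bonds to C10 through the four-atom tether C1–C4. The new stereocentres C7 and C10 are cis because the C10 methyl and the C7 arm are both outside substituents of the Z-C9=C10, E-C7=C8 diene (stereospecific), and their absolute sense follows from the diene face, chosen by a chair-like tether with the C3 silyloxy group equatorial and the C4 hydroxyl, not the C15 methyl, syn-axial to the C10 methyl. The step needs diene-face selectivity and periselectivity over the 1,5-hydrogen shift open to the Z-diene: the first should be secured by the C3 and C4 substituents, the second by the sulfone, which lets closure run near 80 °C, far below the temperature of the sigmatropic shift, while the tether fixes the regiochemistry.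

Step 14
Reactants: 16 cycloadduct
Product: 17 (1R,2S,4aS,7S)-8-(benzenesulfonyl)-2-[(tert-butyldimethylsilyl)oxy]-7-{2-[(tert-butyldimethylsilyl)oxy]ethyl}-1,4a-dimethyl-1,2,3,4,4a,5,6,7-octahydronaphthalen-1-ol
Conditions: H2 (1 atm), RhCl(PPh3)3 (cat.), benzene/EtOH, rt
Reagents that add atoms: none
Why: Homogeneous hydrogenation with the monovalent rhodium catalyst RhCl(PPh3)3 is highly sensitive to substitution and should saturate only the cis-disubstituted C8=C9 bond, the tetrasubstituted electron-poor C5=C6 sulfonyl alkene being inert.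

Step 15
Reactants: 17 alkenyl sulfone
Product: 18 (1R,2S,4aS,7S)-2-[(tert-butyldimethylsilyl)oxy]-7-{2-[(tert-butyldimethylsilyl)oxy]ethyl}-1,4a-dimethyl-1,2,3,4,4a,5,6,7-octahydronaphthalen-1-ol
Conditions: Na(Hg) (6% Na), Na2HPO4, MeOH/THF, −20 °C
Reagents that add atoms: none
Why: Reductive desulfonylation of the alkenyl sulfone by electron transfer from sodium amalgam in buffered methanol should replace the sulfonyl group on C6 by hydrogen with the double bond kept at C5=C6, completing the acetylene-equivalent tactic.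

Step 16
Reactants: 18 bis(silyl ether)
Product: 19 (1R,2S,4aS,7S)-7-(2-hydroxyethyl)-1,4a-dimethyl-1,2,3,4,4a,5,6,7-octahydronaphthalene-1,2-diol
Conditions: Bu4NF, THF, rt
Reagents that add atoms: none
Why: Fluoride-mediated cleavage of both silyl ethers frees the C3 and C12 hydroxyls.

Step 17
Reactants: 19 triol
Product: 20 2-[(2S,4aS,7S,8R)-7,8-dihydroxy-4a,8-dimethyl-2,3,4,4a,5,6,7,8-octahydronaphthalen-2-yl]acetaldehyde
Conditions: [Cu(MeCN)4]OTf (cat.), 2,2′-bipyridine, TEMPO, N-methylimidazole, MeCN, air, rt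
Reagents that add atoms: none
Why: Copper/nitroxyl aerobic oxidation (Stahl oxidation, monovalent copper with TEMPO) is selective for the unhindered primary alcohol over the hindered secondary and the tertiary carbinol and stops at the aldehyde.

Step 18
Reactants: 20 aldehyde
Product: 22 2-[(2R,4aS,7S,8R)-7,8-dihydroxy-4a,8-dimethyl-2,3,4,4a,5,6,7,8-octahydronaphthalen-2-yl]prop-2-enal, via Mannich base 21 (not isolated)
Conditions: Me2N=CH2 I (Eschenmoser's salt), Et3N, CH2Cl2, rt
Reagents that add atoms: N,N-dimethylmethyleneiminium iodide, C[N+](C)=C.[I-]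
Why: Mannich reaction of the aldehyde with Eschenmoser's salt and elimination of dimethylamine from the Mannich base (α-methylenation) installs C13 as the exocyclic methylene.

Step 19
Reactants: 22 α-methylene aldehyde
Product: 23 2-[(2R,4aS,7S,8R)-7,8-dihydroxy-4a,8-dimethyl-2,3,4,4a,5,6,7,8-octahydronaphthalen-2-yl]prop-2-enoic acid
Conditions: NaClO2, NaH2PO4, 2-methylbut-2-ene, t-BuOH/H2O, 0 °C
Reagents that add atoms: sodium chlorite, [Na+].[O-]Cl=O
Why: Pinnick oxidation converts the α-methylene aldehyde into the acrylic acid under buffered conditions that spare the alkenes and the carbinols, hypochlorite being scavenged by 2-methylbut-2-ene.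

Step 20
Reactants: 23 acrylic acid
Product: 24 methyl 2-[(2R,4aS,7S,8R)-7,8-dihydroxy-4a,8-dimethyl-2,3,4,4a,5,6,7,8-octahydronaphthalen-2-yl]prop-2-enoate
Conditions: Me3SiCHN2, MeOH/toluene, 0 °C
Reagents that add atoms: (trimethylsilyl)diazomethane, C[Si](C)(C)C=[N+]=[N-]
Why: O-Methylation of the carboxylic acid with (trimethylsilyl)diazomethane in methanol is fast and neutral, so neither the acrylate nor the doubly allylic C7–H should be disturbed.

Step 21
Reactants: 24 diol methyl ester; 25 angelic acid, (2Z)-2-methylbut-2-enoic acid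
Product: 27 methyl 2-[(2R,4aS,7S,8R)-8-hydroxy-4a,8-dimethyl-7-{[(2Z)-2-methylbut-2-enoyl]oxy}-2,3,4,4a,5,6,7,8-octahydronaphthalen-2-yl]prop-2-enoate (CNP0283268.1), via mixed anhydride 26 (not isolated)
Conditions: 25, 2,4,6-trichlorobenzoyl chloride, Et3N, toluene, rt; then 24, 80 °C
Reagents that add atoms: none
Why: Yamaguchi esterification through the mixed anhydride should acylate the secondary C3 hydroxyl only, the tertiary C4 carbinol being inert, and without a nucleophilic catalyst the Z geometry of the angeloyl group should be kept.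

Compound list
1 | neryl acetate, (2Z)-3,7-dimethylocta-2,6-dien-1-yl acetate | CC(C)=CCC/C(C)=C\COC(C)=O | starting material
2 | (2Z,6E)-8-hydroxy-3,7-dimethylocta-2,6-dien-1-yl acetate | OC/C(C)=C/CC/C(C)=C\COC(C)=O | intermediate
3 | (2Z)-5-[(2R,3R)-3-(hydroxymethyl)-3-methyloxiran-2-yl]-3-methylpent-2-en-1-yl acetate | OC[C@@]1(C)O[C@@H]1CC/C(C)=C\COC(C)=O | intermediate
4 | (2Z,6S,7R)-1-(acetyloxy)-7,8-dihydroxy-3,7-dimethyloct-2-en-6-yl benzoate | OC[C@@](C)(O)[C@@H](OC(=O)c1ccccc1)CC/C(C)=C\COC(C)=O | intermediate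
5 | (2Z,6S,7S)-1-(acetyloxy)-7-hydroxy-3,7-dimethyl-8-oxooct-2-en-6-yl benzoate | O=C[C@@](C)(O)[C@@H](OC(=O)c1ccccc1)CC/C(C)=C\COC(C)=O | intermediate
6 | (2Z,6S,7R)-1-(acetyloxy)-7-hydroxy-3,7-dimethylnon-2-en-8-yn-6-yl benzoate (alkyne diester, formed in the flask, not isolated) | C#C[C@@](C)(O)[C@@H](OC(=O)c1ccccc1)CC/C(C)=C\COC(C)=O | intermediate
7 | (2Z,6S,7R)-3,7-dimethylnon-2-en-8-yne-1,6,7-triol | C#C[C@@](C)(O)[C@@H](O)CC/C(C)=C\CO | intermediate
8 | (2Z,6S,7R)-6,7-dihydroxy-3,7-dimethylnon-2-en-8-ynal | C#C[C@@](C)(O)[C@@H](O)CC/C(C)=C\C=O | intermediate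
9 | (2Z,6S,7R)-6-[(tert-butyldimethylsilyl)oxy]-7-hydroxy-3,7-dimethylnon-2-en-8-ynal | C#C[C@@](C)(O)[C@@H](O[Si](C)(C)C(C)(C)C)CC/C(C)=C\C=O | intermediate
10 | (3-bromopropoxy)(tert-butyl)dimethylsilane | BrCCCO[Si](C)(C)C(C)(C)C | starting material
11 | 5-({3-[(tert-butyldimethylsilyl)oxy]propyl}sulfanyl)-1-phenyl-1H-tetrazole | CC(C)(C)[Si](C)(C)OCCCSc1nnnn1-c1ccccc1 | intermediate
12 | 5-({3-[(tert-butyldimethylsilyl)oxy]propyl}sulfonyl)-1-phenyl-1H-tetrazole | CC(C)(C)[Si](C)(C)OCCCS(=O)(=O)c1nnnn1-c1ccccc1 | intermediate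
13 | (3R,4S,7Z,9E)-4,12-bis[(tert-butyldimethylsilyl)oxy]-3,7-dimethyldodeca-7,9-dien-1-yn-3-ol | C#C[C@@](C)(O)[C@@H](O[Si](C)(C)C(C)(C)C)CC/C(C)=C\C=C\CCO[Si](C)(C)C(C)(C)C | intermediate
14 | (3R,4S,7Z,9E)-4,12-bis[(tert-butyldimethylsilyl)oxy]-3,7-dimethyl-1-(phenylsulfanyl)dodeca-7,9-dien-1-yn-3-ol | c1ccccc1SC#C[C@@](C)(O)[C@@H](O[Si](C)(C)C(C)(C)C)CC/C(C)=C\C=C\CCO[Si](C)(C)C(C)(C)C | intermediate
15 | (3R,4S,7Z,9E)-1-(benzenesulfonyl)-4,12-bis[(tert-butyldimethylsilyl)oxy]-3,7-dimethyldodeca-7,9-dien-1-yn-3-ol (cycloaddition precursor) | O=S(=O)(C#C[C@@](C)(O)[C@@H](O[Si](C)(C)C(C)(C)C)CC/C(C)=C\C=C\CCO[Si](C)(C)C(C)(C)C)c1ccccc1 | intermediate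
16 | (1R,2S,4aR,7R)-8-(benzenesulfonyl)-2-[(tert-butyldimethylsilyl)oxy]-7-{2-[(tert-butyldimethylsilyl)oxy]ethyl}-1,4a-dimethyl-1,2,3,4,4a,7-hexahydronaphthalen-1-ol (5,8-diene with 3β-silyloxy, 4β-OH, 7β arm, 10β-methyl) | CC(C)(C)[Si](C)(C)OCC[C@H]1C(S(=O)(=O)c2ccccc2)=C2[C@](C)(CC[C@H](O[Si](C)(C)C(C)(C)C)[C@]2(C)O)C=C1 | intermediate
17 | (1R,2S,4aS,7S)-8-(benzenesulfonyl)-2-[(tert-butyldimethylsilyl)oxy]-7-{2-[(tert-butyldimethylsilyl)oxy]ethyl}-1,4a-dimethyl-1,2,3,4,4a,5,6,7-octahydronaphthalen-1-ol | CC(C)(C)[Si](C)(C)OCC[C@H]1C(S(=O)(=O)c2ccccc2)=C2[C@](C)(CC[C@H](O[Si](C)(C)C(C)(C)C)[C@]2(C)O)CC1 | intermediate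
18 | (1R,2S,4aS,7S)-2-[(tert-butyldimethylsilyl)oxy]-7-{2-[(tert-butyldimethylsilyl)oxy]ethyl}-1,4a-dimethyl-1,2,3,4,4a,5,6,7-octahydronaphthalen-1-ol | CC(C)(C)[Si](C)(C)OCC[C@H]1C=C2[C@](C)(CC[C@H](O[Si](C)(C)C(C)(C)C)[C@]2(C)O)CC1 | intermediate
19 | (1R,2S,4aS,7S)-7-(2-hydroxyethyl)-1,4a-dimethyl-1,2,3,4,4a,5,6,7-octahydronaphthalene-1,2-diol | OCC[C@H]1C=C2[C@](C)(CC[C@H](O)[C@]2(C)O)CC1 | intermediate
20 | 2-[(2S,4aS,7S,8R)-7,8-dihydroxy-4a,8-dimethyl-2,3,4,4a,5,6,7,8-octahydronaphthalen-2-yl]acetaldehyde | O=CC[C@H]1C=C2[C@](C)(CC[C@H](O)[C@]2(C)O)CC1 | intermediate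
21 | 3-(dimethylamino)-2-[(2R,4aS,7S,8R)-7,8-dihydroxy-4a,8-dimethyl-2,3,4,4a,5,6,7,8-octahydronaphthalen-2-yl]propanal (Mannich base, both epimers at the aldehyde α-carbon, not isolated) | CN(C)CC(C=O)[C@H]1C=C2[C@](C)(CC[C@H](O)[C@]2(C)O)CC1 | intermediate
22 | 2-[(2R,4aS,7S,8R)-7,8-dihydroxy-4a,8-dimethyl-2,3,4,4a,5,6,7,8-octahydronaphthalen-2-yl]prop-2-enal | C=C(C=O)[C@H]1C=C2[C@](C)(CC[C@H](O)[C@]2(C)O)CC1 | intermediate
23 | 2-[(2R,4aS,7S,8R)-7,8-dihydroxy-4a,8-dimethyl-2,3,4,4a,5,6,7,8-octahydronaphthalen-2-yl]prop-2-enoic acid | C=C(C(=O)O)[C@H]1C=C2[C@](C)(CC[C@H](O)[C@]2(C)O)CC1 | intermediate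
24 | methyl 2-[(2R,4aS,7S,8R)-7,8-dihydroxy-4a,8-dimethyl-2,3,4,4a,5,6,7,8-octahydronaphthalen-2-yl]prop-2-enoate | C=C(C(=O)OC)[C@H]1C=C2[C@](C)(CC[C@H](O)[C@]2(C)O)CC1 | intermediate
25 | angelic acid, (2Z)-2-methylbut-2-enoic acid | C/C=C(/C)C(O)=O | starting material
26 | (2Z)-2-methylbut-2-enoic 2,4,6-trichlorobenzoic anhydride (mixed anhydride, not isolated) | C/C=C(/C)C(=O)OC(=O)c1c(Cl)cc(Cl)cc1Cl | intermediate
27 | methyl 2-[(2R,4aS,7S,8R)-8-hydroxy-4a,8-dimethyl-7-{[(2Z)-2-methylbut-2-enoyl]oxy}-2,3,4,4a,5,6,7,8-octahydronaphthalen-2-yl]prop-2-enoate (CNP0283268.1) | C=C(C(=O)OC)[C@H]1C=C2[C@](C)(CC[C@H](OC(=O)/C(C)=C\C)[C@]2(C)O)CC1 | target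

Total step count: 21. Longest linear sequence: 19 steps (steps 1–7 and 10–21, from neryl acetate); steps 8 and 9 make the sulfone 12.

Steps most likely to fail

Step 13. Closure may be slow at the fully substituted C10 terminus of the Z-diene, and diene-face selectivity may erode because allylic strain between the sulfonyl group and the equatorial C15 methyl works against the chair-tether preference. The fallback moves the cycloaddition to the unactivated terminal alkyne 13 and changes the mechanism. Treatment of 13 with [Rh(cod)Cl]2 and AgSbF6 in CH2Cl2 (a metallacycle-mediated [4+2] on monovalent rhodium, known for dienynes) should give the sulfone-free bicyclic 5,8-diene F1, in which no group on C6 opposes the tether control. Hydrogenation of F1 with RhCl(PPh3)3 and H2 would rejoin the route at 18, so that steps 11–15 are bypassed.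

Step 12. The peroxide may attack the conjugated diene in competition with sulfur, and the activated alkyne may react on in the oxidising medium before it is isolated. The fallback needs no oxidant in the presence of the diene. Starting again from 13, the lithium acetylide (n-BuLi, THF, −78 °C) would be sulfinylated with methyl benzenesulfinate to the alkynyl phenyl sulfoxide F2. Heating F2 in toluene (intramolecular Diels–Alder reaction of a sulfinyl alkyne) should give the sulfinyl cycloadduct F3, and hydrogenation with RhCl(PPh3)3 and H2 the C8–C9-saturated alkenyl sulfoxide F4. Sulfoxide–lithium exchange of F4 with t-BuLi at −78 °C and protonation with methanol would return to the route at 18.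

Step 21. Acylation may stall at the hindered C3 carbinol next to the quaternary C4, and the activated angeloyl unit may isomerise from Z to E under forcing conditions. The fallback builds the Z double bond on the ester instead of importing it. From 24, esterification of the C3 hydroxyl with 2-[bis(2,2,2-trifluoroethoxy)phosphoryl]propanoic acid (EDC·HCl, DMAP, CH2Cl2) should give the phosphonopropionate ester F5. Still–Gennari olefination of F5 with acetaldehyde (KN(SiMe3)2, 18-crown-6, THF, −78 °C) should form the Z-trisubstituted alkene and arrive at 27.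

Further compounds
F1 | step 13 | (1R,2S,4aR,7R)-2-[(tert-butyldimethylsilyl)oxy]-7-{2-[(tert-butyldimethylsilyl)oxy]ethyl}-1,4a-dimethyl-1,2,3,4,4a,7-hexahydronaphthalen-1-ol | CC(C)(C)[Si](C)(C)OCC[C@H]1C=C2[C@](C)(CC[C@H](O[Si](C)(C)C(C)(C)C)[C@]2(C)O)C=C1
F2 | step 12 | (3R,4S,7Z,9E)-1-(benzenesulfinyl)-4,12-bis[(tert-butyldimethylsilyl)oxy]-3,7-dimethyldodeca-7,9-dien-1-yn-3-ol, either configuration at sulfur | O=S(C#C[C@@](C)(O)[C@@H](O[Si](C)(C)C(C)(C)C)CC/C(C)=C\C=C\CCO[Si](C)(C)C(C)(C)C)c1ccccc1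
F3 | step 12 | (1R,2S,4aR,7R)-8-(benzenesulfinyl)-2-[(tert-butyldimethylsilyl)oxy]-7-{2-[(tert-butyldimethylsilyl)oxy]ethyl}-1,4a-dimethyl-1,2,3,4,4a,7-hexahydronaphthalen-1-ol, either configuration at sulfur | CC(C)(C)[Si](C)(C)OCC[C@H]1C(S(=O)c2ccccc2)=C2[C@](C)(CC[C@H](O[Si](C)(C)C(C)(C)C)[C@]2(C)O)C=C1
F4 | step 12 | (1R,2S,4aS,7S)-8-(benzenesulfinyl)-2-[(tert-butyldimethylsilyl)oxy]-7-{2-[(tert-butyldimethylsilyl)oxy]ethyl}-1,4a-dimethyl-1,2,3,4,4a,5,6,7-octahydronaphthalen-1-ol, either configuration at sulfur | CC(C)(C)[Si](C)(C)OCC[C@H]1C(S(=O)c2ccccc2)=C2[C@](C)(CC[C@H](O[Si](C)(C)C(C)(C)C)[C@]2(C)O)CC1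
F5 | step 21 | methyl 2-[(2R,4aS,7S,8R)-7-({2-[bis(2,2,2-trifluoroethoxy)phosphoryl]propanoyl}oxy)-8-hydroxy-4a,8-dimethyl-2,3,4,4a,5,6,7,8-octahydronaphthalen-2-yl]prop-2-enoate, either configuration at the phosphonate α-carbon | C=C(C(=O)OC)[C@H]1C=C2[C@](C)(CC[C@H](OC(=O)C(C)P(=O)(OCC(F)(F)F)OCC(F)(F)F)[C@]2(C)O)CC1
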